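The cyclohex-2-enone ring is closed last by a formal [4+2] annulation. A dioxolane that holds the cis-4,5-diol (C4, C5) and carries a CH2I arm (C6) and a CHO arm (C3) on the same face meets a two-carbon phosphonoacetyl thioester. In one pot, nickel-catalysed reductive acylation of the iodide joins C6 to the future carbonyl carbon C1, and the β-ketophosphonate so formed closes C2=C3 by intramolecular Horner–Wadsworth–Emmons olefination. The step exploits the β-hydroxy ketone/γ-hydroxy enone pattern C5(OH)–C6H2–C1(=O)–C2=C3–C4(OH) of the six-membered ring. Both stereocentres come from one Sharpless kinetic resolution; the chain arrives through a 2-bromoalkene.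

Key step: step 11

Remark: ring atoms are numbered C1 (C=O), C2=C3 (alkene), C4 (CHOH), C5 (C(OH)-chain), C6 (CH2) throughout; the kinetic resolution in step 5 can deliver at most half of racemic 11 as 12.

Step 1
Reactants: 1 (E)-hex-3-en-1-ol
Product: 2 (E)-1-bromohex-3-ene
Conditions: CBr4, PPh3, CH2Cl2, 0 °C
Reagents that add atoms: carbon tetrabromide, BrC(Br)(Br)Br
Why: Appel bromination should convert the primary alcohol to the bromide by SN2 displacement of the oxyphosphonium without touching the E-alkene.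

Step 2
Reactants: 2 (E)-1-bromohex-3-ene; 3 1,12-dibromododecane
Product: 5 (E)-18-bromooctadec-3-ene, via Grignard reagent 4 (not isolated)
Conditions: Mg turnings, THF, 20 °C; then added to 3 (3 equiv), Li2CuCl4 (3 mol %), THF, −10 °C → 20 °C
Reagents that add atoms: none
Why: Kochi-type copper-catalysed sp3–sp3 coupling of a primary Grignard reagent with a primary alkyl bromide, in which the excess of dibromide should hold the reaction at mono-substitution and the homoallylic Grignard reagent should keep its E geometry.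

Step 3
Reactants: 5 (E)-18-bromooctadec-3-ene; 6 2,3-dibromoprop-1-ene
Product: 8 (18E)-2-bromohenicosa-1,18-diene, via Grignard reagent 7 (not isolated)
Conditions: Mg turnings, THF, 40 °C; then 6 (1.2 equiv), copper iodide CuI (5 mol %), THF, 0 °C → 20 °C
Reagents that add atoms: none
Why: Copper-catalysed allylic substitution of the Grignard reagent on the allylic C–Br bond of 6 (SN2 and SN2′ lead to the same product) should leave the vinylic bromide in place.

Step 4
Reactants: 8 (18E)-2-bromohenicosa-1,18-diene; 9 (tert-butyldimethylsilyloxy)acetaldehyde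
Product: 11 rac-(19E)-1-[(tert-butyldimethylsilyl)oxy]-3-methylidenedocos-19-en-2-ol, via alkenyllithium 10 (not isolated)
Conditions: t-BuLi (2 equiv), Et2O, −78 °C; then 9, −78 → 0 °C; H2O work-up
Reagents that add atoms: none
Why: Bromine–lithium exchange gives the 2-alkenyllithium, whose 1,2-addition to the aldehyde should give the racemic secondary allylic alcohol.

Step 5
Reactants: 11 rac-(19E)-1-[(tert-butyldimethylsilyl)oxy]-3-methylidenedocos-19-en-2-ol
Product: 12 (1R)-2-[(tert-butyldimethylsilyl)oxy]-1-{(2S)-2-[(16E)-nonadec-16-en-1-yl]oxiran-2-yl}ethan-1-ol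
Conditions: Ti(OiPr)4 (15 mol %), diisopropyl D-(−)-tartrate (20 mol %), t-BuOOH (0.55 equiv), 4 Å molecular sieves, CH2Cl2, −20 °C, stopped near half conversion
Reagents that add atoms: tert-butyl hydroperoxide, CC(C)(C)OO
Why: Sharpless kinetic resolution by asymmetric epoxidation, in which the D-tartrate catalyst should epoxidise the (2S)-alcohol fast and erythro-selectively (this sets the quaternary epoxide carbon relative to the carbinol in the sense needed for C4 and C5), leave the (2R)-alcohol behind and ignore the remote alkene.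

Step 6
Reactants: 12 (1R)-2-[(tert-butyldimethylsilyl)oxy]-1-{(2S)-2-[(16E)-nonadec-16-en-1-yl]oxiran-2-yl}ethan-1-ol
Product: 13 (2R,3R,19E)-1-[(tert-butyldimethylsilyl)oxy]-3-(iodomethyl)docos-19-ene-2,3-diol
Conditions: LiI, AcOH, THF, 20 °C
Reagents that add atoms: lithium iodide, [Li+].[I-]
Why: Regioselective halohydrin formation, in which iodide should open the 2,2-disubstituted epoxide by SN2 attack at the CH2 terminus, so the C–O bond and the configuration at the quaternary carbon stay intact.

Step 7
Reactants: 13 (2R,3R,19E)-1-[(tert-butyldimethylsilyl)oxy]-3-(iodomethyl)docos-19-ene-2,3-diol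
Product: 14 tert-butyl({(4R,5R)-5-(iodomethyl)-2,2-dimethyl-5-[(16E)-nonadec-16-en-1-yl]-1,3-dioxolan-4-yl}methoxy)dimethylsilane
Conditions: 2,2-dimethoxypropane, PPTS (cat.), CH2Cl2, 20 °C
Reagents that add atoms: 2,2-dimethoxypropane, COC(C)(C)OC
Why: Acid-catalysed transketalisation should tie the secondary/tertiary 1,2-diol into a dioxolane that protects both hydroxyls and holds the CH2I and CH2OSi arms cis on the five-membered ring.

Step 8
Reactants: 14 tert-butyl({(4R,5R)-5-(iodomethyl)-2,2-dimethyl-5-[(16E)-nonadec-16-en-1-yl]-1,3-dioxolan-4-yl}methoxy)dimethylsilane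
Product: 15 {(4R,5R)-5-(iodomethyl)-2,2-dimethyl-5-[(16E)-nonadec-16-en-1-yl]-1,3-dioxolan-4-yl}methanol
Conditions: HF·pyridine, pyridine, THF, 0 → 20 °C
Reagents that add atoms: none
Why: Fluoride-driven desilylation of the primary silyl ether under buffered, non-basic conditions should free the alcohol without forming an alkoxide that could displace the cis CH2I group and without opening the ketal.

Step 9
Reactants: 15 {(4R,5R)-5-(iodomethyl)-2,2-dimethyl-5-[(16E)-nonadec-16-en-1-yl]-1,3-dioxolan-4-yl}methanol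
Product: 16 (4S,5R)-5-(iodomethyl)-2,2-dimethyl-5-[(16E)-nonadec-16-en-1-yl]-1,3-dioxolane-4-carbaldehyde
Conditions: Dess–Martin periodinane, pyridine, CH2Cl2, 0 °C; used at once
Reagents that add atoms: none
Why: Dess–Martin oxidation should give the α-alkoxy aldehyde under near-neutral conditions that spare the adjacent C–H stereocentre, the ketal and the alkyl iodide.

Step 10
Reactants: 17 (diethoxyphosphoryl)acetic acid
Product: 18 S-(pyridin-2-yl) 2-(diethoxyphosphoryl)ethanethioate
Conditions: 2,2′-dipyridyl disulfide, PPh3, CH2Cl2, 20 °C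
Reagents that add atoms: 2,2′-dipyridyl disulfide, c1ccc(nc1)SSc1ccccn1
Why: Mukaiyama redox condensation should activate the acid as its acyloxyphosphonium salt and deliver the 2-pyridyl thioester.

Step 11
Reactants: 16 (4S,5R)-5-(iodomethyl)-2,2-dimethyl-5-[(16E)-nonadec-16-en-1-yl]-1,3-dioxolane-4-carbaldehyde; 18 S-(pyridin-2-yl) 2-(diethoxyphosphoryl)ethanethioate
Product: 20 (3aR,7aS)-2,2-dimethyl-7a-[(16E)-nonadec-16-en-1-yl]-7,7a-dihydro-1,3-benzodioxol-6(3aH)-one, via β-ketophosphonate 19 (not isolated)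
Conditions: NiCl2·DME (10 mol %), 4,4′-di-tert-butyl-2,2′-bipyridine (10 mol %), Zn dust (2 equiv), DMA, 20 °C; then LiCl, iPr2NEt, MeCN, 0 → 20 °C (one pot)
Reagents that add atoms: none
Why: Zerovalent nickel inserts into the C–S bond of 18, the acylnickel captures the primary radical generated from the C–I bond of 16 (zinc as terminal reductant) and reductive elimination forges C6–C1 to give 19, after which LiCl/iPr2NEt deprotonate C2 between phosphoryl and carbonyl and the carbanion adds to the aldehyde and loses diethyl phosphate to form C2=C3. The closest known reactions are the nickel-catalysed cross-electrophile ketone synthesis from alkyl iodides and 2-pyridyl thioesters and the Masamune–Roush intramolecular Horner–Wadsworth–Emmons olefination. The six-membered carbocycle closes by 6-exo-trig attack of C2 on the aldehyde carbon C3, and the ring enforces the cis geometry of the new alkene. No new stereocentre is formed; the dioxolane carries C4 and C5 through unchanged, and the mild amine/LiCl base is chosen to avoid epimerisation at C4 and β-elimination of the ring oxygen. The step needs activation of the C–I bond in the presence of the aldehyde, which the radical/nickel manifold should secure, and intramolecular rather than intermolecular olefination, which the cis placement of both arms on the dioxolane should secure.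

Step 12
Reactants: 20 (3aR,7aS)-2,2-dimethyl-7a-[(16E)-nonadec-16-en-1-yl]-7,7a-dihydro-1,3-benzodioxol-6(3aH)-one
Product: 21 (4R,5S)-4,5-dihydroxy-5-[(16E)-nonadec-16-en-1-yl]cyclohex-2-en-1-one
Conditions: CF3CO2H/H2O (9:1), 0 °C, short contact time; NaHCO3 quench
Reagents that add atoms: none
Why: Acid-catalysed hydrolysis of the isopropylidene ketal at low temperature should release the cis-diol before the β-hydroxy ketone can lose water.

Compound list
1 | (E)-hex-3-en-1-ol | CC/C=C/CCO | starting material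
2 | (E)-1-bromohex-3-ene | CC/C=C/CCBr | intermediate
3 | 1,12-dibromododecane | BrCCCCCCCCCCCCBr | starting material
4 | (E)-hex-3-en-1-ylmagnesium bromide | CC/C=C/CC[Mg]Br | intermediate
5 | (E)-18-bromooctadec-3-ene | CC/C=C/CCCCCCCCCCCCCCBr | intermediate
6 | 2,3-dibromoprop-1-ene | C=C(Br)CBr | starting material
7 | (E)-octadec-15-en-1-ylmagnesium bromide | CC/C=C/CCCCCCCCCCCCCC[Mg]Br | intermediate
8 | (18E)-2-bromohenicosa-1,18-diene | CC/C=C/CCCCCCCCCCCCCCCC(Br)=C | intermediate
9 | (tert-butyldimethylsilyloxy)acetaldehyde | CC(C)(C)[Si](C)(C)OCC=O | starting material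
10 | (18E)-henicosa-1,18-dien-2-yllithium | CC/C=C/CCCCCCCCCCCCCCCC([Li])=C | intermediate
11 | rac-(19E)-1-[(tert-butyldimethylsilyl)oxy]-3-methylidenedocos-19-en-2-ol | CC/C=C/CCCCCCCCCCCCCCCC(=C)C(O)CO[Si](C)(C)C(C)(C)C | intermediate
12 | (1R)-2-[(tert-butyldimethylsilyl)oxy]-1-{(2S)-2-[(16E)-nonadec-16-en-1-yl]oxiran-2-yl}ethan-1-ol | CC/C=C/CCCCCCCCCCCCCCC[C@]1(CO1)[C@H](O)CO[Si](C)(C)C(C)(C)C | intermediate
13 | (2R,3R,19E)-1-[(tert-butyldimethylsilyl)oxy]-3-(iodomethyl)docos-19-ene-2,3-diol | CC/C=C/CCCCCCCCCCCCCCC[C@](O)(CI)[C@H](O)CO[Si](C)(C)C(C)(C)C | intermediate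
14 | tert-butyl({(4R,5R)-5-(iodomethyl)-2,2-dimethyl-5-[(16E)-nonadec-16-en-1-yl]-1,3-dioxolan-4-yl}methoxy)dimethylsilane | CC/C=C/CCCCCCCCCCCCCCC[C@@]1(CI)OC(C)(C)O[C@@H]1CO[Si](C)(C)C(C)(C)C | intermediate
15 | {(4R,5R)-5-(iodomethyl)-2,2-dimethyl-5-[(16E)-nonadec-16-en-1-yl]-1,3-dioxolan-4-yl}methanol | CC/C=C/CCCCCCCCCCCCCCC[C@@]1(CI)OC(C)(C)O[C@@H]1CO | intermediate
16 | (4S,5R)-5-(iodomethyl)-2,2-dimethyl-5-[(16E)-nonadec-16-en-1-yl]-1,3-dioxolane-4-carbaldehyde | CC/C=C/CCCCCCCCCCCCCCC[C@@]1(CI)OC(C)(C)O[C@@H]1C=O | intermediate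
17 | (diethoxyphosphoryl)acetic acid | CCOP(=O)(CC(=O)O)OCC | starting material
18 | S-(pyridin-2-yl) 2-(diethoxyphosphoryl)ethanethioate | CCOP(=O)(CC(=O)Sc1ccccn1)OCC | intermediate
19 | diethyl (3-{(4S,5S)-5-formyl-2,2-dimethyl-4-[(16E)-nonadec-16-en-1-yl]-1,3-dioxolan-4-yl}-2-oxopropyl)phosphonate | CC/C=C/CCCCCCCCCCCCCCC[C@@]1(CC(=O)CP(=O)(OCC)OCC)OC(C)(C)O[C@@H]1C=O | intermediate
20 | (3aR,7aS)-2,2-dimethyl-7a-[(16E)-nonadec-16-en-1-yl]-7,7a-dihydro-1,3-benzodioxol-6(3aH)-one (acetonide of 21) | CC/C=C/CCCCCCCCCCCCCCC[C@]12CC(=O)C=C[C@H]1OC(C)(C)O2 | intermediate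
21 | (4R,5S)-4,5-dihydroxy-5-[(16E)-nonadec-16-en-1-yl]cyclohex-2-en-1-one | CC/C=C/CCCCCCCCCCCCCCC[C@]1(O)CC(=O)C=C[C@H]1O | target

Total step count: 12. Longest linear sequence: 11 steps (steps 1–9, 11, 12); step 10 is a one-step side branch.

Steps most likely to fail

1. Step 11. The free aldehyde may be consumed under the reductive nickel/zinc conditions (reduction, pinacol coupling or addition of an alkylmetal), or the amine stage may erode C4 before ring closure. Fallback: set out from silyl ether 14, so that no aldehyde is present during the C–C coupling. The same nickel-catalysed coupling with 18 should give the silyl-protected ketophosphonate F1, HF·pyridine the hydroxy ketophosphonate F2, and Dess–Martin oxidation the keto aldehyde 19, now isolated. K2CO3 with 18-crown-6 in toluene then closes the ring and the route is rejoined at 20.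

2. Step 5. The rate difference between the enantiomers or the erythro/threo discrimination may be too small, so that 12 is formed with poor enantiomeric and diastereomeric purity. Fallback: set out from racemic 11 and replace resolution by reagent control. Dess–Martin oxidation should give the enone F3. Reduction with (S)-2-methyl-CBS-oxazaborolidine and catecholborane (the branched alkenyl group acting as the large substituent) should give the (2S)-allylic alcohol F4. Hydroxyl-directed epoxidation with VO(acac)2 and t-BuOOH, erythro-selective through allylic 1,2-strain, rejoins the route at 12.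

3. Step 12. Under acid the β-hydroxy ketone may lose water across C5–C6 and then at C4, ending in aromatisation to the alkylphenol. Fallback: set out from iodo diol 13 and replace the ketal by fluoride-labile silyl ethers. Aqueous HF in MeCN should give the triol F5 and Et3SiOTf/2,6-lutidine the tris(triethylsilyl) ether F6. Swern oxidation, which oxidises the primary triethylsilyl ether directly, should give the aldehyde F7. The one-pot nickel acylation/olefination with 18 should then give the bis-silylated enone F9 by way of the ketophosphonate F8. Buffered HF·pyridine removes both silyl groups without acid and rejoins the route at 21.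

Further compounds
F1 | step 11 | diethyl (3-{(4S,5R)-5-({[tert-butyl(dimethyl)silyl]oxy}methyl)-2,2-dimethyl-4-[(16E)-nonadec-16-en-1-yl]-1,3-dioxolan-4-yl}-2-oxopropyl)phosphonate | CC/C=C/CCCCCCCCCCCCCCC[C@@]1(CC(=O)CP(=O)(OCC)OCC)OC(C)(C)O[C@@H]1CO[Si](C)(C)C(C)(C)C
F2 | step 11 | diethyl (3-{(4S,5R)-5-(hydroxymethyl)-2,2-dimethyl-4-[(16E)-nonadec-16-en-1-yl]-1,3-dioxolan-4-yl}-2-oxopropyl)phosphonate | CC/C=C/CCCCCCCCCCCCCCC[C@@]1(CC(=O)CP(=O)(OCC)OCC)OC(C)(C)O[C@@H]1CO
F3 | step 5 | (19E)-1-[(tert-butyldimethylsilyl)oxy]-3-methylidenedocos-19-en-2-one | CC/C=C/CCCCCCCCCCCCCCCC(=C)C(=O)CO[Si](C)(C)C(C)(C)C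
F4 | step 5 | (2S,19E)-1-[(tert-butyldimethylsilyl)oxy]-3-methylidenedocos-19-en-2-ol | CC/C=C/CCCCCCCCCCCCCCCC(=C)[C@H](O)CO[Si](C)(C)C(C)(C)C
F5 | step 12 | (2R,3R,19E)-3-(iodomethyl)docos-19-ene-1,2,3-triol | CC/C=C/CCCCCCCCCCCCCCC[C@](O)(CI)[C@H](O)CO
F6 | step 12 | (2R,3R,19E)-3-(iodomethyl)-1,2,3-tris[(triethylsilyl)oxy]docos-19-ene | CC/C=C/CCCCCCCCCCCCCCC[C@](O[Si](CC)(CC)CC)(CI)[C@H](O[Si](CC)(CC)CC)CO[Si](CC)(CC)CC
F7 | step 12 | (2S,3R,19E)-3-(iodomethyl)-2,3-bis[(triethylsilyl)oxy]docos-19-enal | CC/C=C/CCCCCCCCCCCCCCC[C@](O[Si](CC)(CC)CC)(CI)[C@H](O[Si](CC)(CC)CC)C=O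
F8 | step 12 | diethyl {(4S,20E)-2-oxo-4-[(1S)-2-oxo-1-(triethylsilyloxy)ethyl]-4-(triethylsilyloxy)tricos-20-en-1-yl}phosphonate | CC/C=C/CCCCCCCCCCCCCCC[C@](O[Si](CC)(CC)CC)(CC(=O)CP(=O)(OCC)OCC)[C@H](O[Si](CC)(CC)CC)C=O
F9 | step 12 | (4R,5S)-5-[(16E)-nonadec-16-en-1-yl]-4,5-bis[(triethylsilyl)oxy]cyclohex-2-en-1-one | CC/C=C/CCCCCCCCCCCCCCC[C@]1(O[Si](CC)(CC)CC)CC(=O)C=C[C@H]1O[Si](CC)(CC)CC
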